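**Retrosynthetic overview**
1. Target ⇒ aryl–alkenyl C–C bond: last-step Suzuki–Miyaura coupling of a 7-bromo-1,4-benzodioxane with an (E)-3-hydroxypropenyl boronate, without protecting groups.
2. The 1,4-dioxane ring is the only ring made (both arenes are bought). Both C–O bonds and both stereocenters come from one oxidative union of 5-bromo-3-methoxycatechol with (E)-isoelemicin: catechol → o-quinone, then a catalytic enantioselective inverse-demand oxa-[4+2]. This is the laboratory counterpart of oxidative 8–O–4′ coupling followed by 7–O–3′ closure.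
3. Catechol ⇐ Dakin oxidation of 5-bromo-o-vanillin; (E)-isoelemicin ⇐ Suzuki coupling of 5-bromo-1,2,3-trimethoxybenzene.
4. The bromine steers the regiochemistry of the cycloaddition and is the later coupling handle.

Assumption: the four starting materials are bought; the catalyst enantiomer in step 3 is the one that gives the configuration drawn, and the sense of induction must be confirmed on the first batch (both catalyst enantiomers are equally available).

**Step 1**
Reactants: 1 5-bromo-2-hydroxy-3-methoxybenzaldehyde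
Product: 3 5-bromo-3-methoxybenzene-1,2-diol, via aryl formate 2 (not isolated)
Conditions: 30% aq H2O2 (1.3 equiv), NaOH (1.1 equiv), H2O/THF, 0 °C → rt, N2; then 1 M HCl
Reagents that add atoms: hydrogen peroxide, OO
Why: Dakin oxidation – hydroperoxide adds to the o-hydroxy aldehyde, the electron-rich aryl group migrates to oxygen to give formate 2, which is saponified in the flask; ArBr and ArOMe are inert and no stereocenter is involved.

**Step 2**
Reactants: 4 5-bromo-1,2,3-trimethoxybenzene; 5 4,4,5,5-tetramethyl-2-[(E)-prop-1-enyl]-1,3,2-dioxaborolane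
Product: 6 1,2,3-trimethoxy-5-[(E)-prop-1-enyl]benzene ((E)-isoelemicin)
Conditions: Pd(dppf)Cl2 (3 mol%), K3PO4, dioxane/H2O 4:1, 80 °C
Reagents that add atoms: none
Why: Suzuki–Miyaura coupling, in which transmetalation and reductive elimination retain the (E)-geometry of 5; no stereocenter is formed.

**Step 3**
Reactants: 3 5-bromo-3-methoxybenzene-1,2-diol; 6 (E)-isoelemicin
Product: 8 (2R,3R)-7-bromo-5-methoxy-3-methyl-2-(3,4,5-trimethoxyphenyl)-2,3-dihydro-1,4-benzodioxine, via o-quinone 7 (not isolated)
Conditions: Ag2O (3 equiv), 4 Å MS, CH2Cl2, 0 °C, 15 min, filter cold under Ar; then o-tolyl-CBS oxazaborolidine·Tf2NH (20 mol%, used as whichever enantiomer delivers (2R,3R)-8), slow addition of 6 (1.5 equiv), CH2Cl2, −78 → −40 °C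
Reagents that add atoms: none
Why: Proposed new method: the cationic oxazaborolidine binds the more basic C1=O of quinone 7 (conjugated with the 3-OMe through the diene, lone pair syn to C6–H) and lowers the LUMO of the O=C–C=O unit, so the nucleophilic β-carbon of 6 bonds first to O2 (the oxygen next to the OMe-bearing carbon, para to Br; the phenoxide left on O1 is stabilised by meta-Br and meta-OMe) and the trimethoxybenzylic cation closes suprafacially onto boron-bound O1, which gives the biosynthetic regiochemistry and turns the (E)-alkene into the 2,3-trans ring (also the thermodynamic arrangement), while (2R,3R) is set by endo approach of the alkene, its aryl ring stacked over the quinone, to the quinone face not covered by the catalyst phenyl group; the closest known reaction types are the thermal inverse-electron-demand [4+2] of o-quinones with electron-rich styrenes giving trans-1,4-benzodioxanes and the oxazaborolidinium-catalysed enantioselective cycloadditions of p-quinones with electron-rich alkenes, where the new stereocenters also lie only on the alkene carbons.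

**Step 4**
Reactants: 8 (2R,3R)-7-bromo-5-methoxy-3-methyl-2-(3,4,5-trimethoxyphenyl)-2,3-dihydro-1,4-benzodioxine; 9 (E)-3-(4,4,5,5-tetramethyl-1,3,2-dioxaborolan-2-yl)prop-2-en-1-ol
Product: 10 (E)-3-[(2R,3R)-8-methoxy-2-methyl-3-(3,4,5-trimethoxyphenyl)-2,3-dihydro-1,4-benzodioxin-6-yl]prop-2-en-1-ol
Conditions: SPhos Pd G3 (3 mol%), K3PO4 (3 equiv), THF/H2O 5:1, 60 °C
Reagents that add atoms: none
Why: Suzuki–Miyaura coupling of the aryl bromide with the alkenyl boronate retains the (E)-geometry and tolerates the free primary alcohol; the mildly basic, non-acidic conditions leave both ether stereocenters untouched.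

**Compound list**
1 | 5-bromo-2-hydroxy-3-methoxybenzaldehyde | COc1cc(Br)cc(C=O)c1O | starting material
2 | 5-bromo-2-hydroxy-3-methoxyphenyl formate | COc1cc(Br)cc(OC=O)c1O | intermediate
3 | 5-bromo-3-methoxybenzene-1,2-diol | COc1cc(Br)cc(O)c1O | intermediate
4 | 5-bromo-1,2,3-trimethoxybenzene | COc1cc(Br)cc(OC)c1OC | starting material
5 | 4,4,5,5-tetramethyl-2-[(E)-prop-1-enyl]-1,3,2-dioxaborolane | C/C=C/B1OC(C)(C)C(C)(C)O1 | starting material
6 | 1,2,3-trimethoxy-5-[(E)-prop-1-enyl]benzene ((E)-isoelemicin) | COc1cc(/C=C/C)cc(OC)c1OC | intermediate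
7 | 5-bromo-3-methoxycyclohexa-3,5-diene-1,2-dione | COC1=CC(Br)=CC(=O)C1=O | intermediate
8 | (2R,3R)-7-bromo-5-methoxy-3-methyl-2-(3,4,5-trimethoxyphenyl)-2,3-dihydro-1,4-benzodioxine | COc1cc([C@H]2Oc3cc(Br)cc(OC)c3O[C@@H]2C)cc(OC)c1OC | intermediate
9 | (E)-3-(4,4,5,5-tetramethyl-1,3,2-dioxaborolan-2-yl)prop-2-en-1-ol | OC/C=C/B1OC(C)(C)C(C)(C)O1 | starting material
10 | (E)-3-[(2R,3R)-8-methoxy-2-methyl-3-(3,4,5-trimethoxyphenyl)-2,3-dihydro-1,4-benzodioxin-6-yl]prop-2-en-1-ol | COc1cc([C@H]2Oc3cc(/C=C/CO)cc(OC)c3O[C@@H]2C)cc(OC)c1OC | target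

**Totals**
Total step count: 4. Longest linear sequence: 3 (steps 1, 3, 4).

**Steps most likely to fail**

Step 3 (untested asymmetric cycloaddition: low ee, acid-induced dimerisation of 6, dimerisation of 7, regioisomer). The fallback sets out from 3 and returns at 8. Catechol 3 is cross-coupled with bought (E)-2,6-dimethoxy-4-(prop-1-enyl)phenol (COc1cc(/C=C/C)cc(OC)c1O) using Ag2O in toluene/acetone at rt. This is the classical phenoxy-radical coupling: the O2 radical of 3 joins C8 of the propenylphenol radical and the quinone methide is trapped by the neighbouring OH. It gives racemic trans 4-(7-bromo-5-methoxy-3-methyl-2,3-dihydro-1,4-benzodioxin-2-yl)-2,6-dimethoxyphenol F1. Methylation (MeI, K2CO3, acetone) gives the racemic bromide rac-8 F2. Preparative chiral SFC (amylose phase, CO2/MeOH) then delivers 8 and the discarded (2S,3S)-antipode F3.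

Step 4 (slow oxidative addition into the electron-rich bromide, protodeboronation of 9, Pd-mediated isomerisation of the allylic alcohol). The fallback sets out from 8 and returns at 10. A Heck reaction with methyl acrylate (Pd(OAc)2, P(o-tol)3, Et3N, DMF, 100 °C) gives methyl (E)-3-[(2R,3R)-8-methoxy-2-methyl-3-(3,4,5-trimethoxyphenyl)-2,3-dihydro-1,4-benzodioxin-6-yl]prop-2-enoate F4. 1,2-Reduction with DIBAL-H (CH2Cl2, −78 °C) then gives 10.

Step 1 (air- and peroxide-sensitivity of catechol 3 in alkali, over-oxidation). The fallback sets out from 4 and returns at 3. Ether cleavage with BBr3 (2.0 equiv, CH2Cl2, −78 → 0 °C) removes the hindered central methyl first; the aryloxy-dibromoborane then cleaves one neighbouring ether intramolecularly to a cyclic catechol borate, which spares the third ether. Aqueous work-up gives 3. No new compound is made (none F0).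

**Further compounds**
F1 | step 3 | rac-4-[(2R,3R)-7-bromo-5-methoxy-3-methyl-2,3-dihydro-1,4-benzodioxin-2-yl]-2,6-dimethoxyphenol (racemate, trans) | COc1cc([C@H]2Oc3cc(Br)cc(OC)c3O[C@@H]2C)cc(OC)c1O.COc1cc([C@@H]2Oc3cc(Br)cc(OC)c3O[C@H]2C)cc(OC)c1O
F2 | step 3 | rac-(2R,3R)-7-bromo-5-methoxy-3-methyl-2-(3,4,5-trimethoxyphenyl)-2,3-dihydro-1,4-benzodioxine (racemate, trans) | COc1cc([C@H]2Oc3cc(Br)cc(OC)c3O[C@@H]2C)cc(OC)c1OC.COc1cc([C@@H]2Oc3cc(Br)cc(OC)c3O[C@H]2C)cc(OC)c1OC
F3 | step 3 | (2S,3S)-7-bromo-5-methoxy-3-methyl-2-(3,4,5-trimethoxyphenyl)-2,3-dihydro-1,4-benzodioxine | COc1cc([C@@H]2Oc3cc(Br)cc(OC)c3O[C@H]2C)cc(OC)c1OC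
F4 | step 4 | methyl (E)-3-[(2R,3R)-8-methoxy-2-methyl-3-(3,4,5-trimethoxyphenyl)-2,3-dihydro-1,4-benzodioxin-6-yl]prop-2-enoate | COc1cc([C@H]2Oc3cc(/C=C/C(=O)OC)cc(OC)c3O[C@@H]2C)cc(OC)c1OC
F0 | step 1 | none | none
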